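## Retrosynthetic overview

1. Numbering: C1 = oxirane carbon bearing C7H2OBz, C2 = CHOAc, C3 = CHOBz, C4=C5, C6 = oxirane CH; β is the face of the C2 oxygen. The feature the plan rests on: with C7 set aside and the oxirane reopened with inversion at C6, the oxygens on C6, C1, C2, C3 of the cyclohex-4-ene alternate β, α, β, α, which is the all-trans, C2-symmetric tetrol pattern of conduritol B, and C1 alone carries one extra carbon, the oxygenated C7.
2. Oxirane C1–O–C6 ⇐ O1 alkoxide displacing a 6β-mesylate (inversion at C6); O7 and O3 benzoates by stepwise acylation; the O2 acetate is carried from early on.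
3. C1–O1 and C7–O7 ⇐ OsO4 on the exocyclic C1=C7 alkene of 6-methylene-cyclohexene 11 ⇐ C1 ketone ⇐ 3,6-di-O-TBS conduritol B, whose O1 and O2 hydroxyls are homotopic.
4. Conduritol B ⇐ anti-benzene dioxide ⇐ lipase-resolved all-trans 5,6-dibromocyclohex-2-ene-1,4-diol ⇐ p-benzoquinone.
5. Ring order: the carbocycle is bought and never rebuilt; two transient oxiranes are closed (step 4) and reopened (step 5); the target oxirane is the last ring closed (step 14).

Key step: step 10

Assumption: in step 3 the lipase is taken to acetylate the (1R,4R,5S,6S) enantiomer faster (the usual preference when CHBr is the large and CH= the medium substituent at the carbinol), so the needed (1S,4S,5R,6R)-diol is the unreacted fraction; were the preference reversed, the diacetate fraction would be taken and de-acetylated in methanol by the base of step 4.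

## Route

Step 1
Reactants: 1 p-benzoquinone
Product: 2 (±)-trans-5,6-dibromocyclohex-2-ene-1,4-dione
Conditions: Br2 (1.0 equiv), CHCl3, 0 °C
Reagents that add atoms: bromine, BrBr
Why: Electrophilic anti addition of Br2 across one quinone C=C should give the racemic trans-dibromide, the remaining ene-dione C=C being too electron-poor to add a second equivalent at 0 °C.

Step 2
Reactants: 2 (±)-trans-5,6-dibromocyclohex-2-ene-1,4-dione
Product: 3 (±)-all-trans-5,6-dibromocyclohex-2-ene-1,4-diol
Conditions: NaBH4, Et2O/H2O, 0 °C
Reagents that add atoms: none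
Why: Borohydride 1,2-reduction of both ketones, with hydride reaching each carbonyl from the face remote from the bromine on the 1,3-related carbon, should place every hydroxyl trans to its neighbouring bromine and the two hydroxyls trans to each other (C2-symmetric all-trans diol).

Step 3
Reactants: 3 (±)-all-trans-5,6-dibromocyclohex-2-ene-1,4-diol
Product: 4 (1S,4S,5R,6R)-5,6-dibromocyclohex-2-ene-1,4-diol (unreacted enantiomer)
Conditions: immobilised Candida antarctica lipase B, vinyl acetate, t-BuOMe, 40 °C, to slightly beyond half conversion; chromatography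
Reagents that add atoms: none
Why: Lipase-catalysed kinetic resolution by irreversible transesterification should acetylate both carbinols of the (1R,4R,5S,6S) enantiomer, which is removed as its diacetate, and leave 4 enantiomerically pure.

Step 4
Reactants: 4 (1S,4S,5R,6R)-5,6-dibromocyclohex-2-ene-1,4-diol
Product: 5 anti-benzene dioxide, (1S,2S,4S,7S)-3,8-dioxatricyclo[5.1.0.0(2,4)]oct-5-ene
Conditions: powdered KOH (2.5 equiv), Et2O, 0 °C → rt
Reagents that add atoms: none
Why: Twofold intramolecular Williamson etherification (3-exo-tet), each alkoxide being trans to the adjacent bromide and displacing it with inversion, should give the bis-oxirane with the two oxygens on opposite faces.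

Step 5
Reactants: 5 anti-benzene dioxide
Product: 6 conduritol B, (1R,2S,3S,4R)-cyclohex-5-ene-1,2,3,4-tetrol (target numbering from here: O1 α, O2 β, O3 α, O6 β)
Conditions: HClO4 (cat.), THF/H2O, rt; neutralisation with basic ion-exchange resin
Reagents that add atoms: water, O
Why: Acid-catalysed hydrolytic opening of both vinyl oxiranes, water attacking the allylic carbons C3 and C6 with inversion, should give the all-trans tetrol, the C2 symmetry making the two openings equivalent.

Step 6
Reactants: 6 conduritol B
Product: 7 3,6-bis-O-(tert-butyldimethylsilyl)conduritol B (1α,2β-diol free)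
Conditions: TBSCl (2.2 equiv), imidazole, DMF, −10 → 0 °C
Reagents that add atoms: tert-butyldimethylsilyl chloride, CC(C)(C)[Si](C)(C)Cl
Why: Regioselective silylation should take the two allylic hydroxyls, each flanked by an sp2 CH and only one carbinol, ahead of the inner hydroxyls flanked by two oxygenated carbons, and each new silyl ether further screens its inner neighbour.

Step 7
Reactants: 7 3,6-bis-O-TBS conduritol B
Product: 9 2β-O-acetyl-3,6-bis-O-TBS conduritol B (1α-OH free), via stannylene acetal 8 (not isolated)
Conditions: Bu2SnO (1.05 equiv), toluene, reflux (Dean–Stark); then AcCl (1.0 equiv), 0 °C; aqueous work-up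
Reagents that add atoms: acetyl chloride, CC(=O)Cl; dibutyltin oxide, CCCC[Sn](=O)CCCC (its atoms stay in 8 only)
Why: Stannylene-acetal-mediated monoacylation should stop after one acetyl transfer, and because the two oxygens are homotopic (C2 axis) only one monoacetate can form and acetyl migration between them is degenerate.

Step 8
Reactants: 9 2β-O-acetyl-3,6-bis-O-TBS conduritol B
Product: 10 (2β)-acetoxy-(3α,6β)-bis(TBS-oxy)cyclohex-4-en-1-one
Conditions: Dess–Martin periodinane (1.5 equiv), NaHCO3, CH2Cl2, 0 °C → rt
Reagents that add atoms: none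
Why: Dess–Martin oxidation of the single free secondary alcohol under buffered, non-basic conditions should give the β,γ-unsaturated ketone without enolisation toward C2 or C6.

Step 9
Reactants: 10 (2β)-acetoxy-(3α,6β)-bis(TBS-oxy)cyclohex-4-en-1-one
Product: 11 1-methylene-(2β)-acetoxy-(3α,6β)-bis(TBS-oxy)cyclohex-4-ene (key-step precursor)
Conditions: Cp2TiMe2 (1.5–2 equiv), toluene, 65 °C, dark
Reagents that add atoms: dimethyltitanocene, C[Ti+2]C.c1cc[cH-]c1.c1cc[cH-]c1
Why: Petasis methylenation (thermally generated Cp2Ti=CH2, [2+2] with the C=O, collapse of the oxatitanacyclobutane) is non-basic, so the enolisable ketone should survive, and with limited reagent the ketone carbonyl reacts ahead of the acetate carbonyl.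

Step 10
Reactants: 11 1-methylene-(2β)-acetoxy-(3α,6β)-bis(TBS-oxy)cyclohex-4-ene
Product: 13 C1,C7-diol (1α-hydroxy-1β-hydroxymethyl; 2β-OAc; 3α,6β-OTBS), via osmate ester 12 (not isolated)
Conditions: OsO4 (5 mol%), NMO (1.1 equiv), acetone/H2O 9:1, 0 °C → rt; Na2SO3 quench
Reagents that add atoms: osmium tetroxide, O=[Os](=O)(=O)=O; N-methylmorpholine N-oxide, C[N+]1([O-])CCOCC1
Why: OsO4 adds suprafacially to C1=C7 by [3+2] cycloaddition to give the hexavalent osmium glycolate 12, which NMO reoxidises and water hydrolyses to the tertiary C1 and primary C7 hydroxyls; this is the standard catalytic OsO4/NMO dihydroxylation of a 1,1-disubstituted alkene. No ring of the target is closed (only the transient five-membered osmate ring forms). The one new stereocentre, C1, is set by the substrate: the allylic C2 acetoxy and C6 silyloxy groups both lie on the β face, so osmium should approach the α face, anti to both allylic C–O bonds as is general for osmylation of allylic ethers and esters, placing O1 α (trans to O6, as the later displacement at C6 requires) and C7 β. The step needs site selectivity for C1=C7 over C4=C5 and α-face selectivity; the ring alkene has a bulky allylic silyloxy group on each of its faces (O3 α, O6 β) and so offers no face anti to both, whereas the exocyclic alkene has an unobstructed α face, and the oxidant is limited to about one equivalent. Near-neutral conditions and prompt work-up are meant to keep the C2 acetyl from moving to O7.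

Step 11
Reactants: 13 C1,C7-diol
Product: 14 7-O-benzoate of 13 (1α-OH free)
Conditions: BzCl (1.1 equiv), pyridine, CH2Cl2, −20 → 0 °C
Reagents that add atoms: benzoyl chloride, O=C(Cl)c1ccccc1
Why: Selective O-acylation should take the primary hydroxyl and leave the tertiary C1 hydroxyl untouched.

Step 12
Reactants: 14 7-O-benzoate
Product: 15 triol (1α,3α,6β-OH; 2β-OAc; 7-OBz)
Conditions: HF·pyridine, pyridine/THF, 0 °C → rt
Reagents that add atoms: none
Why: Fluoride-mediated cleavage of both silyl ethers under buffered acidic conditions should free O3 and O6 without the base-induced acyl migration that a basic fluoride source would risk.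

Step 13
Reactants: 15 triol
Product: 16 3α-O-benzoate (1α,6β-diol; 2β-OAc; 7-OBz)
Conditions: BzCl (1.05 equiv), pyridine, CH2Cl2, −40 → −10 °C
Reagents that add atoms: benzoyl chloride, O=C(Cl)c1ccccc1
Why: Regioselective acylation should favour O3, flanked by CH(OAc) and an sp2 CH, over O6, which sits next to the fully substituted C1, while the tertiary O1 is inert.

Step 14
Reactants: 16 3α-O-benzoate
Product: 18 target epoxide, via C6 mesylate 17 (not isolated)
Conditions: MsCl (1.2 equiv), Et3N, CH2Cl2, −20 °C; then DBU (2 equiv), 0 °C → rt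
Reagents that add atoms: methanesulfonyl chloride, CS(=O)(=O)Cl (its atoms stay in 17 only; none reach 18)
Why: Sulfonylation (via sulfene) of the only secondary hydroxyl, then intramolecular Williamson closure (3-exo-tet) in which the α-O1 alkoxide attacks C6 antiperiplanar to the β-mesylate with inversion, should give the α-oxirane, the non-nucleophilic base leaving the three esters intact.

## Compound list

1 | p-benzoquinone | O=C1C=CC(=O)C=C1 | starting material
2 | (±)-trans-5,6-dibromocyclohex-2-ene-1,4-dione (racemate, both enantiomers written) | O=C1C=CC(=O)[C@H](Br)[C@H]1Br.O=C1C=CC(=O)[C@@H](Br)[C@@H]1Br | intermediate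
3 | (±)-all-trans-5,6-dibromocyclohex-2-ene-1,4-diol (racemate, both enantiomers written) | Br[C@H]1[C@H](Br)[C@@H](O)C=C[C@@H]1O.Br[C@@H]1[C@@H](Br)[C@H](O)C=C[C@H]1O | intermediate
4 | (1S,4S,5R,6R)-5,6-dibromocyclohex-2-ene-1,4-diol | Br[C@H]1[C@H](Br)[C@@H](O)C=C[C@@H]1O | intermediate
5 | anti-benzene dioxide, (1S,2S,4S,7S)-3,8-dioxatricyclo[5.1.0.0(2,4)]oct-5-ene | [C@H]12O[C@H]1C=C[C@@H]1O[C@@H]12 | intermediate
6 | conduritol B, (1R,2S,3S,4R)-cyclohex-5-ene-1,2,3,4-tetrol | O[C@@H]1[C@@H](O)[C@H](O)C=C[C@H]1O | intermediate
7 | 3,6-bis-O-TBS conduritol B (1α,2β-diol) | O[C@@H]1[C@@H](O)[C@H](O[Si](C)(C)C(C)(C)C)C=C[C@H]1O[Si](C)(C)C(C)(C)C | intermediate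
8 | O1,O2-dibutylstannylene acetal of 7 | CCCC[Sn]1(CCCC)O[C@@H]2[C@@H](O1)[C@H](O[Si](C)(C)C(C)(C)C)C=C[C@H]2O[Si](C)(C)C(C)(C)C | intermediate
9 | 2β-O-acetyl-3,6-bis-O-TBS conduritol B | O[C@@H]1[C@@H](OC(C)=O)[C@H](O[Si](C)(C)C(C)(C)C)C=C[C@H]1O[Si](C)(C)C(C)(C)C | intermediate
10 | (2β)-acetoxy-(3α,6β)-bis(TBS-oxy)cyclohex-4-en-1-one | O=C1[C@@H](OC(C)=O)[C@H](O[Si](C)(C)C(C)(C)C)C=C[C@H]1O[Si](C)(C)C(C)(C)C | intermediate
11 | 1-methylene-(2β)-acetoxy-(3α,6β)-bis(TBS-oxy)cyclohex-4-ene | C=C1[C@@H](OC(C)=O)[C@H](O[Si](C)(C)C(C)(C)C)C=C[C@H]1O[Si](C)(C)C(C)(C)C | intermediate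
12 | cyclic hexavalent osmium glycolate of 11 (O1 α, C7 β) | O=[Os]1(=O)OC[C@@]2(O1)[C@@H](OC(C)=O)[C@H](O[Si](C)(C)C(C)(C)C)C=C[C@H]2O[Si](C)(C)C(C)(C)C | intermediate
13 | 1α-hydroxy-1β-hydroxymethyl diol (2β-OAc; 3α,6β-OTBS) | OC[C@@]1(O)[C@@H](OC(C)=O)[C@H](O[Si](C)(C)C(C)(C)C)C=C[C@H]1O[Si](C)(C)C(C)(C)C | intermediate
14 | 7-O-benzoate of 13 | O=C(OC[C@@]1(O)[C@@H](OC(C)=O)[C@H](O[Si](C)(C)C(C)(C)C)C=C[C@H]1O[Si](C)(C)C(C)(C)C)c1ccccc1 | intermediate
15 | 1α,3α,6β-triol (2β-OAc; 7-OBz) | O=C(OC[C@@]1(O)[C@@H](OC(C)=O)[C@H](O)C=C[C@H]1O)c1ccccc1 | intermediate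
16 | 3α-O-benzoate, 1α,6β-diol (2β-OAc; 7-OBz) | O=C(OC[C@@]1(O)[C@@H](OC(C)=O)[C@H](OC(=O)c2ccccc2)C=C[C@H]1O)c1ccccc1 | intermediate
17 | 6β-O-mesylate of 16 | O=C(OC[C@@]1(O)[C@@H](OC(C)=O)[C@H](OC(=O)c2ccccc2)C=C[C@H]1OS(C)(=O)=O)c1ccccc1 | intermediate
18 | [(1S,2S,3R,6S)-2-acetoxy-3-(benzoyloxy)-7-oxabicyclo[4.1.0]hept-4-en-1-yl]methyl benzoate | CC(=O)O[C@H]1[C@H](OC(=O)c2ccccc2)C=C[C@@H]2O[C@@]21COC(=O)c1ccccc1 | target

## Step count and risks

Total: 14 steps, all in one linear sequence; longest linear sequence 14 steps from p-benzoquinone.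

Steps most likely to fail:

**Step 10 (key step).** Osmium may also add to the ring alkene C4=C5 (loss of site selectivity and over-oxidation), may approach the β face of C1=C7 (poor facial selectivity), or the C2 acetyl may migrate to O7 once the diol is free. The fallback sets out from 11 and returns at 14. The exocyclic alkene would be epoxidised with mCPBA (NaHCO3-buffered CH2Cl2, 0 °C); the peracid meets a silyloxy group on either face of C4=C5 but an open α face at C1=C7, and should give the α-spiro-oxirane F1. The oxirane would then be opened at its unhindered CH2 terminus C7 with benzoic acid and catalytic tetrabutylammonium benzoate (toluene, 60 °C). This forms the C7 benzoate and the tertiary C1 hydroxyl of 14 in one operation and never exposes a free primary hydroxyl beside the acetate.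

**Step 9.** The titanium methylidene may also methylenate the acetate carbonyl, and during the heating the β,γ-unsaturated ketone may enolise toward C6, losing the C6 configuration or aromatising. The fallback sets out from 7 and returns at 11; it moves the acetylation behind the methylenation. One of the homotopic hydroxyls would be silylated with TESCl (1.0 equiv, imidazole, DMF, −20 °C) to the mono-triethylsilyl ether F2. Dess–Martin oxidation would give the ketone F3, and Cp2TiMe2 in excess (no ester is present to compete, so the reaction can be driven quickly) the triethylsilyl-protected diene F4. Selective removal of the triethylsilyl group (PPTS, MeOH, 0 °C) would give the allylic alcohol F5, and acetylation (Ac2O, pyridine, DMAP, 0 °C) gives 11.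

**Step 13.** Acylation may fail to discriminate the two secondary allylic hydroxyls O3 and O6, giving regioisomeric and doubly benzoylated material. The fallback sets out from 15 and returns at 18; it closes the oxirane before the last benzoate is introduced. Mitsunobu cyclodehydration (PPh3, DIAD, toluene, 0 °C → rt) acts on the only vicinal diol, O1/O6: phosphorus activates the secondary O6 and the tertiary O1 displaces it with inversion at C6, which should give the epoxy alcohol F6. The single remaining hydroxyl O3 would then be benzoylated (BzCl, pyridine, DMAP, CH2Cl2, 0 °C) to 18.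

## Further compounds

F1 | step 10 | α-spiro-oxirane at C1/C7 (2β-OAc; 3α,6β-OTBS) | C1O[C@@]12[C@@H](OC(C)=O)[C@H](O[Si](C)(C)C(C)(C)C)C=C[C@H]2O[Si](C)(C)C(C)(C)C
F2 | step 9 | 2β-O-triethylsilyl-3,6-bis-O-TBS conduritol B | O[C@@H]1[C@@H](O[Si](CC)(CC)CC)[C@H](O[Si](C)(C)C(C)(C)C)C=C[C@H]1O[Si](C)(C)C(C)(C)C
F3 | step 9 | (2β)-triethylsilyloxy-(3α,6β)-bis(TBS-oxy)cyclohex-4-en-1-one | O=C1[C@@H](O[Si](CC)(CC)CC)[C@H](O[Si](C)(C)C(C)(C)C)C=C[C@H]1O[Si](C)(C)C(C)(C)C
F4 | step 9 | 1-methylene-(2β)-triethylsilyloxy-(3α,6β)-bis(TBS-oxy)cyclohex-4-ene | C=C1[C@@H](O[Si](CC)(CC)CC)[C@H](O[Si](C)(C)C(C)(C)C)C=C[C@H]1O[Si](C)(C)C(C)(C)C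
F5 | step 9 | 1-methylene-(3α,6β)-bis(TBS-oxy)cyclohex-4-en-2β-ol | C=C1[C@@H](O)[C@H](O[Si](C)(C)C(C)(C)C)C=C[C@H]1O[Si](C)(C)C(C)(C)C
F6 | step 13 | 3α-hydroxy epoxide (target lacking the O3 benzoyl group) | CC(=O)O[C@H]1[C@H](O)C=C[C@@H]2O[C@@]21COC(=O)c1ccccc1
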